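**Plan**

Numbering used throughout: oxolane O1, C2 (pentyl), C3 (acyloxy), C4 (CH2), C5; C1' is the side-chain carbinol carbon.
Retrosynthetic cuts, in order: the myristate C–O bond at C3; C1'–H (ketone reduction) and C1'–C2' (Grignard addition to a C5 aldehyde); C5–H and C5–C1' (vinyl addition to a γ-lactone, then ionic reduction of the lactol); the ring bond C3–C4; the O1–C5 ester bond; the pentyl C–C bond next to C2 (epoxide opening).
Forward: the only ring arises first, as a 4-benzyloxy-5-pentyl γ-lactone, by closing C3–C4 through carbenoid C–H insertion of a diazoacetate; the lactone carbonyl (C5) is then turned into the C5 stereocentre, and the dec-9-enyl chain is joined before ester formation and ketone reduction.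
Enabling feature: in the open precursor C3 is an OCH2 carbon whose C–H bonds are made hydridic by the ether oxygen and lie 1,5 to the carbene carbon (C4), which hangs on O1 through the C5 ester carbonyl; O1, C5 and C4 therefore arrive as one diazoacetate unit and the oxolane ring closes with the C3 oxygen already in place.
Stereochemistry: C2 is bought with (S)-benzyl glycidyl ether; C3 follows from C2 in the insertion (retention at carbon, cis to pentyl, reinforced by the chiral catalyst); C5 follows from C3 (hydride attack cis to the C3 oxygen); C1' follows from C5 (Felkin–Anh reduction).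

Key step: step 4

Remark on the chemistry: the (4S)-series of the rhodium carboxamidate is assumed to be the partner matched to the (S)-configured C2 centre of 6 (removal of the pro-S OCH2 hydrogen); C2, not the catalyst, fixes the absolute configuration.

**Route**

Step 1
Reactants: 1 (S)-2-[(benzyloxy)methyl]oxirane ((S)-benzyl glycidyl ether); 2 n-butylmagnesium chloride
Product: 3 (2S)-1-(benzyloxy)heptan-2-ol
Conditions: n-BuMgCl (1.3 equiv), CuI (10 mol %), THF, −40 to 0 °C; aq. NH4Cl
Reagents that add atoms: none
Why: Copper-catalysed Grignard opening of a terminal epoxide at its unsubstituted carbon (SN2) builds the pentyl chain without touching the C2 stereocentre, which is bought with the glycidyl ether.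

Step 2
Reactants: 3 (2S)-1-(benzyloxy)heptan-2-ol; 4 bromoacetyl bromide
Product: 5 (2S)-1-(benzyloxy)heptan-2-yl bromoacetate
Conditions: BrCH2COBr (1.5 equiv), pyridine (2 equiv), CH2Cl2, 0 °C
Reagents that add atoms: none
Why: O-Acylation of the secondary alcohol with an acid bromide installs the two carbons that become C4 and C5 together with the O1–C5 ester link, and no bond to the stereocentre is broken.

Step 3
Reactants: 5 (2S)-1-(benzyloxy)heptan-2-yl bromoacetate
Product: 6 (2S)-1-(benzyloxy)heptan-2-yl diazoacetate
Conditions: TsNHNHTs (2 equiv), DBU (5 equiv), THF, 0 °C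
Reagents that add atoms: N,N'-ditosylhydrazine, Cc1ccc(cc1)S(=O)(=O)NNS(=O)(=O)c1ccc(C)cc1
Why: SN2 displacement of bromide by the hydrazine anion followed by base-induced loss of two sulfinate ions is the standard conversion of a bromoacetate into a diazoacetate, under conditions that leave the ester and the benzyl ether alone.

Step 4
Reactants: 6 (2S)-1-(benzyloxy)heptan-2-yl diazoacetate
Product: 7 (4S,5S)-4-(benzyloxy)-5-pentyloxolan-2-one
Conditions: Rh2(4S-MPPIM)4 (1 mol %; MPPIM = methyl 2-oxo-1-(3-phenylpropanoyl)imidazolidine-4-carboxylate), CH2Cl2, reflux, 6 added by syringe pump over 10 h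
Reagents that add atoms: none
Why: Loss of N2 from 6 on the divalent rhodium carboxamidate gives a transient, catalyst-bound electrophilic carbene at the future C4, which inserts into the C3–H bond through a concerted, hydride-transfer-like three-centre transition state with retention at C3; the closest known reaction type is the intramolecular carbenoid C–H insertion of alkyl diazoacetates to γ-butyrolactones, in particular of 2-alkoxyethyl and 1,3-dialkoxy-2-propyl diazoacetates. The oxolan-2-one ring closes in the 1,5-mode (five-membered cyclic transition state made of the carbene carbon, C5, O1, C2 and C3) by forming the C4–C3 bond only. The new C3 stereocentre is set by which of the two diastereotopic OCH2 hydrogens is replaced: the resident C2 centre places the pentyl group pseudo-equatorial in the envelope-like transition state and the ligand wall of the (4S)-catalyst is expected to present the pro-S hydrogen, so that benzyloxy and pentyl end up cis (4S,5S). The step needs site selectivity for the ether-activated C3–H over the unactivated first CH2 of the pentyl chain (also 1,5), the benzylic OCH2 (1,7) and the carbinol C–H (1,4), and chemoselectivity for insertion over oxonium-ylide formation at the benzyl ether oxygen, addition to the arene and carbene dimerisation. The lone pair of the ether oxygen on C3 makes exactly that C–H bond the most hydridic one, the electron-rich carboxamidate ligands make the carbene selective enough to respond to it and disfavour the ylide and arene pathways, and slow addition keeps the diazo ester dilute.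

Step 5
Reactants: 7 (4S,5S)-4-(benzyloxy)-5-pentyloxolan-2-one; 8 vinylmagnesium bromide
Product: 9 (4S,5S)-4-(benzyloxy)-2-ethenyl-5-pentyloxolan-2-ol (both anomers, used crude)
Conditions: CH2=CHMgBr (1.2 equiv), THF, −78 °C; aq. NH4Cl at −78 °C
Reagents that add atoms: none
Why: Grignard mono-addition to a γ-lactone works because the tetrahedral magnesium alkoxide is stable at −78 °C and releases the lactol only on quench, and the anomeric centre formed here is removed in the next step.

Step 6
Reactants: 9 (4S,5S)-4-(benzyloxy)-2-ethenyl-5-pentyloxolan-2-ol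
Product: 10 (2S,3S,5R)-3-(benzyloxy)-5-ethenyl-2-pentyloxolane
Conditions: Et3SiH (3 equiv), BF3·OEt2 (2 equiv), CH2Cl2, −78 to −40 °C
Reagents that add atoms: none
Why: Lewis-acid ionisation of the lactol and silane reduction of the transient oxocarbenium ion (ionic hydrogenation of a ketose-type lactol) should deliver hydride on the inside face of the envelope that holds the C3 benzyloxy group pseudo-axial and the C2 pentyl group pseudo-equatorial, that is cis to the C3 oxygen, so that the vinyl group ends up trans to both ring substituents (5R).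

Step 7
Reactants: 10 (2S,3S,5R)-3-(benzyloxy)-5-ethenyl-2-pentyloxolane
Product: 12 (2R,4S,5S)-4-(benzyloxy)-5-pentyloxolane-2-carbaldehyde, via secondary ozonide 11 (not isolated)
Conditions: O3, CH2Cl2, −78 °C (Sudan red 7B as end-point indicator); then PPh3, −78 °C to rt
Reagents that add atoms: ozone, [O-][O+]=O
Why: Ozonolysis of the only C=C bond with reductive work-up gives the α-alkoxy aldehyde without touching C5, and the indicator dye stops the reaction before the benzyl ether is attacked.

Step 8
Reactants: 12 (2R,4S,5S)-4-(benzyloxy)-5-pentyloxolane-2-carbaldehyde; 13 9-bromonon-1-ene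
Product: 15 1-[(2R,4S,5S)-4-(benzyloxy)-5-pentyloxolan-2-yl]dec-9-en-1-ol (both C1 epimers), via non-8-en-1-ylmagnesium bromide 14 (not isolated)
Conditions: 13, Mg, THF, rt; then 12, THF, −78 °C; aq. NH4Cl
Reagents that add atoms: none
Why: Grignard addition to the aldehyde forms the C1'–C2' bond and brings in the terminal alkene, and the configuration at C1' does not matter here because the carbinol is oxidised in the next step.

Step 9
Reactants: 15 1-[(2R,4S,5S)-4-(benzyloxy)-5-pentyloxolan-2-yl]dec-9-en-1-ol
Product: 16 1-[(2R,4S,5S)-4-(benzyloxy)-5-pentyloxolan-2-yl]dec-9-en-1-one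
Conditions: Dess–Martin periodinane (1.3 equiv), NaHCO3, CH2Cl2, 0 °C to rt
Reagents that add atoms: none
Why: Dess–Martin oxidation under buffered, non-basic conditions converges both C1' epimers to one ketone and should not epimerise the adjacent C5.

Step 10
Reactants: 16 1-[(2R,4S,5S)-4-(benzyloxy)-5-pentyloxolan-2-yl]dec-9-en-1-one
Product: 17 1-[(2R,4S,5S)-4-hydroxy-5-pentyloxolan-2-yl]dec-9-en-1-one
Conditions: BCl3 (2 equiv), pentamethylbenzene (3 equiv), CH2Cl2, −78 °C; MeOH quench, then water
Reagents that add atoms: none
Why: Lewis-acid cleavage of the benzyl ether with an arene scavenger (Friedel–Crafts capture of the benzyl cation) frees the C3 hydroxyl at a temperature where the terminal alkene, the ketone and the ring ether should stay intact, whereas hydrogenolysis is ruled out by the alkene.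

Step 11
Reactants: 17 1-[(2R,4S,5S)-4-hydroxy-5-pentyloxolan-2-yl]dec-9-en-1-one; 18 tetradecanoyl chloride
Product: 19 (2S,3S,5R)-5-(dec-9-enoyl)-2-pentyloxolan-3-yl tetradecanoate
Conditions: C13H27COCl (1.3 equiv), pyridine (3 equiv), DMAP (cat.), CH2Cl2, 0 °C
Reagents that add atoms: none
Why: DMAP-catalysed acylation of the only free hydroxyl gives the C3 myristate with retention, while the ketone keeps C1' masked so that no hydroxyl differentiation is needed.

Step 12
Reactants: 19 (2S,3S,5R)-5-(dec-9-enoyl)-2-pentyloxolan-3-yl tetradecanoate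
Product: 20 (2S,3S,5R)-5-[(1R)-1-hydroxydec-9-en-1-yl]-2-pentyloxolan-3-yl tetradecanoate
Conditions: LiBH(s-Bu)3 (1.1 equiv), THF, −78 °C; aq. NH4Cl at −78 °C
Reagents that add atoms: none
Why: Felkin–Anh-controlled reduction of the α-alkoxy ketone by a bulky hydride, with the C5–O1 bond anti to the incoming hydride and attack past the C5 hydrogen, should give the threo (1'R) carbinol, and at −78 °C the ester and the alkene are not reduced.

**Compound list**

1 | (S)-2-[(benzyloxy)methyl]oxirane | C(OCc1ccccc1)[C@@H]1CO1 | starting material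
2 | n-butylmagnesium chloride | CCCC[Mg]Cl | starting material
3 | (2S)-1-(benzyloxy)heptan-2-ol | CCCCC[C@H](O)COCc1ccccc1 | intermediate
4 | bromoacetyl bromide | BrCC(Br)=O | starting material
5 | (2S)-1-(benzyloxy)heptan-2-yl bromoacetate | CCCCC[C@H](OC(=O)CBr)COCc1ccccc1 | intermediate
6 | (2S)-1-(benzyloxy)heptan-2-yl diazoacetate | CCCCC[C@H](OC(=O)C=[N+]=[N-])COCc1ccccc1 | intermediate
7 | (4S,5S)-4-(benzyloxy)-5-pentyloxolan-2-one | O=C1C[C@H](OCc2ccccc2)[C@H](CCCCC)O1 | intermediate
8 | vinylmagnesium bromide | C=C[Mg]Br | starting material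
9 | (4S,5S)-4-(benzyloxy)-2-ethenyl-5-pentyloxolan-2-ol (both anomers) | C=CC1(O)C[C@H](OCc2ccccc2)[C@H](CCCCC)O1 | intermediate
10 | (2S,3S,5R)-3-(benzyloxy)-5-ethenyl-2-pentyloxolane | C=C[C@H]1C[C@H](OCc2ccccc2)[C@H](CCCCC)O1 | intermediate
11 | 3-[(2R,4S,5S)-4-(benzyloxy)-5-pentyloxolan-2-yl]-1,2,4-trioxolane (secondary ozonide) | C1OC(OO1)[C@H]1C[C@H](OCc2ccccc2)[C@H](CCCCC)O1 | intermediate
12 | (2R,4S,5S)-4-(benzyloxy)-5-pentyloxolane-2-carbaldehyde | O=C[C@H]1C[C@H](OCc2ccccc2)[C@H](CCCCC)O1 | intermediate
13 | 9-bromonon-1-ene | C=CCCCCCCCBr | starting material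
14 | non-8-en-1-ylmagnesium bromide | C=CCCCCCCC[Mg]Br | intermediate
15 | 1-[(2R,4S,5S)-4-(benzyloxy)-5-pentyloxolan-2-yl]dec-9-en-1-ol (both C1 epimers) | C=CCCCCCCCC(O)[C@H]1C[C@H](OCc2ccccc2)[C@H](CCCCC)O1 | intermediate
16 | 1-[(2R,4S,5S)-4-(benzyloxy)-5-pentyloxolan-2-yl]dec-9-en-1-one | C=CCCCCCCCC(=O)[C@H]1C[C@H](OCc2ccccc2)[C@H](CCCCC)O1 | intermediate
17 | 1-[(2R,4S,5S)-4-hydroxy-5-pentyloxolan-2-yl]dec-9-en-1-one | C=CCCCCCCCC(=O)[C@H]1C[C@H](O)[C@H](CCCCC)O1 | intermediate
18 | tetradecanoyl chloride | CCCCCCCCCCCCCC(Cl)=O | starting material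
19 | (2S,3S,5R)-5-(dec-9-enoyl)-2-pentyloxolan-3-yl tetradecanoate | C=CCCCCCCCC(=O)[C@H]1C[C@H](OC(=O)CCCCCCCCCCCCC)[C@H](CCCCC)O1 | intermediate
20 | (2S,3S,5R)-5-[(1R)-1-hydroxydec-9-en-1-yl]-2-pentyloxolan-3-yl tetradecanoate | C=CCCCCCCC[C@@H](O)[C@H]1C[C@H](OC(=O)CCCCCCCCCCCCC)[C@H](CCCCC)O1 | target

**Step count and risks**

Total step count: 12. Longest linear sequence: 12 steps (1 to 20); all other building blocks are commercial.

Step 4. The process at risk is poor discrimination between the two diastereotopic C3 hydrogens (loss of the cis relationship) if catalyst and C2 centre prove mismatched, together with competing insertion into the pentyl chain. The fallback gives up hydrogen selection and sets C3 by substrate-controlled hydrogenation. It sets out from 6. Decomposition with the achiral catalyst Rh2(acam)4 (acam = acetamidate) in CH2Cl2 should give the lactone as a C4-epimer mixture, (5S)-4-(benzyloxy)-5-pentyloxolan-2-one F1. Hydrogenolysis (H2, Pd/C, EtOAc) should give (5S)-4-hydroxy-5-pentyloxolan-2-one F2. Dess–Martin oxidation erases the C4 centre and should give the tetronic acid (S)-4-hydroxy-5-pentylfuran-2(5H)-one F3. Hydrogenation over Rh/Al2O3 (H2, EtOAc) should add hydrogen anti to the pentyl group and give (4S,5S)-4-hydroxy-5-pentyloxolan-2-one F4. Acid-catalysed benzylation (benzyl 2,2,2-trichloroacetimidate, TfOH cat., CH2Cl2) comes back to the route at 7.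

Step 6. The process at risk is hydride capture at the terminal carbon of the vinyl-substituted oxocarbenium ion (conjugate reduction), fed by any over-addition in step 5, and erosion of facial selectivity. The fallback uses an alkynyl group as the vinyl surrogate, whose ketose-type lactols are reduced cleanly at the ring carbon. It sets out from 7. Lithium (trimethylsilyl)acetylide (Me3SiC≡CH, n-BuLi, THF, −78 °C) should give (4S,5S)-4-(benzyloxy)-5-pentyl-2-[(trimethylsilyl)ethynyl]oxolan-2-ol F5. Et3SiH and BF3·OEt2 (CH2Cl2, −78 °C) should give, by the same inside attack, {[(2R,4S,5S)-4-(benzyloxy)-5-pentyloxolan-2-yl]ethynyl}trimethylsilane F6. K2CO3 in MeOH should give (2S,3S,5R)-3-(benzyloxy)-5-ethynyl-2-pentyloxolane F7. Semi-hydrogenation (H2, Pd/CaCO3 poisoned with Pb(OAc)2, quinoline) comes back to the route at 10.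

Step 10. The process at risk is Lewis-acid damage during ether cleavage: opening of the oxolane ring, addition of HCl to the terminal alkene, or epimerisation at C5 next to the ketone. The fallback removes the benzyl group before the alkene enters and makes the C1'–C2' bond last. It sets out from 12. Hydrogenolysis (H2, Pd/C, EtOAc) should give (2R,4S,5S)-4-hydroxy-5-pentyloxolane-2-carbaldehyde F8. Acylation with 18 (pyridine, DMAP cat., CH2Cl2, 0 °C) should give (2S,3S,5R)-5-formyl-2-pentyloxolan-3-yl tetradecanoate F9. Addition of 14 in the presence of MgBr2·OEt2 (CH2Cl2/Et2O, −78 °C) should attack the aldehyde much faster than the ester and, through the five-membered chelate of the aldehyde oxygen and O1, give the threo carbinol. It comes back to the route at 20 and replaces steps 8 to 12, at the price of lower expected control at C1' than in the ketone reduction.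

**Further compounds**

F1 | step 4 | (5S)-4-(benzyloxy)-5-pentyloxolan-2-one (C4 epimer mixture) | O=C1CC(OCc2ccccc2)[C@H](CCCCC)O1
F2 | step 4 | (5S)-4-hydroxy-5-pentyloxolan-2-one (C4 epimer mixture) | O=C1CC(O)[C@H](CCCCC)O1
F3 | step 4 | (S)-4-hydroxy-5-pentylfuran-2(5H)-one | O=C1C=C(O)[C@H](CCCCC)O1
F4 | step 4 | (4S,5S)-4-hydroxy-5-pentyloxolan-2-one | O=C1C[C@H](O)[C@H](CCCCC)O1
F5 | step 6 | (4S,5S)-4-(benzyloxy)-5-pentyl-2-[(trimethylsilyl)ethynyl]oxolan-2-ol | C[Si](C)(C)C#CC1(O)C[C@H](OCc2ccccc2)[C@H](CCCCC)O1
F6 | step 6 | {[(2R,4S,5S)-4-(benzyloxy)-5-pentyloxolan-2-yl]ethynyl}trimethylsilane | C[Si](C)(C)C#C[C@H]1C[C@H](OCc2ccccc2)[C@H](CCCCC)O1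
F7 | step 6 | (2S,3S,5R)-3-(benzyloxy)-5-ethynyl-2-pentyloxolane | C#C[C@H]1C[C@H](OCc2ccccc2)[C@H](CCCCC)O1
F8 | step 10 | (2R,4S,5S)-4-hydroxy-5-pentyloxolane-2-carbaldehyde | O=C[C@H]1C[C@H](O)[C@H](CCCCC)O1
F9 | step 10 | (2S,3S,5R)-5-formyl-2-pentyloxolan-3-yl tetradecanoate | O=C[C@H]1C[C@H](OC(=O)CCCCCCCCCCCCC)[C@H](CCCCC)O1
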